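**Retrosynthetic overview**
- Feature: the only ring is a 4-hydroxy-2H-pyran-3(6H)-one (O1, stereogenic C2, ketone C3, enol carbon C4, C5, methylene C6). The enol oxygen on C4 is next to C5, and C5 carries C1'H2–C2'H=C3'H (E)–C4'H(CH3). The array O–C4=C5–C1'–C2'=C3' is what a Claisen shift leaves behind, so C5–C1' is cut back to a secondary allyl enol ether O(C4)–C3', whose C3' configuration does not matter.
- This ether is cut at O–C3' (Mitsunobu) into the C5-unsubstituted diosphenol and a vinyl carbinol. The carbinol comes from ethyl (S)-3-hydroxybutanoate by anti-methylation, silylation, DIBAL reduction and vinyl Grignard addition.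
- The diosphenol goes back through epoxy ketone, enone and lactol to an (S)-furyl carbinol (Achmatowicz). The carbinol comes from a vinylogous Mukaiyama aldol of 3-methylbut-2-enoic acid with furfural, O-alkylation with methyl 6-bromohexanoate and a tartrate-controlled kinetic resolution.
- Ring order: the pyranone is made first. The side chain is then attached at oxygen and moved to C5, and desilylation and enzymatic methyl ester hydrolysis finish the route.

Key step: step 14

Assumption: the lactol carbon, the two oxirane carbons, the carbinol/ether carbon C3' and the transient sp3 C5 are carried as mixtures because each is erased later. The target is taken as the C3-keto/C4-enol tautomer drawn.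

**Step 1**
Reactants: 1 3-methylbut-2-enoic acid
Product: 2 1,1-bis(trimethylsilyloxy)-3-methylbuta-1,3-diene
Conditions: LDA (2.2 equiv), THF, −78 to 0 °C; TMSCl (2.5 equiv), −78 °C to rt; filtered under Ar, distilled
Reagents that add atoms: chlorotrimethylsilane, C[Si](C)(C)Cl
Why: Double deprotonation (carboxyl OH, then a γ-methyl C–H) gives the dienediolate, and O-silylation of both oxygens should give the bis(silyl) ketene acetal, the usual nucleophile for a vinylogous Mukaiyama aldol reaction.

**Step 2**
Reactants: 2 1,1-bis(trimethylsilyloxy)-3-methylbuta-1,3-diene; 3 furfural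
Product: 5 racemic (E)-5-(furan-2-yl)-5-hydroxy-3-methylpent-2-enoic acid, via bis-silylated aldol adduct 4 (not isolated)
Conditions: Sc(OTf)3 (5 mol %), CH2Cl2, −78 °C; aq. citric acid–THF, 0 °C; extraction into aq. NaHCO3, re-acidification to pH 4
Reagents that add atoms: none
Why: Vinylogous Mukaiyama aldol reaction in which the Lewis-acid-activated aldehyde is attacked through an open transition state by the unhindered γ-CH2 terminus of the extended (s-trans) dienolate, which should give the 2E acid, racemic at the carbinol (resolved in step 4), while any 2Z adduct closes to a neutral lactone on acidification and stays behind in the acid–base extraction.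

**Step 3**
Reactants: 5 racemic (E)-5-(furan-2-yl)-5-hydroxy-3-methylpent-2-enoic acid; 6 methyl 6-bromohexanoate
Product: 7 racemic 6-methoxy-6-oxohexyl (E)-5-(furan-2-yl)-5-hydroxy-3-methylpent-2-enoate
Conditions: Cs2CO3 (1.0 equiv), DMF, rt
Reagents that add atoms: none
Why: SN2 O-alkylation of the caesium carboxylate by the primary bromide, in which the far less acidic secondary alcohol stays un-ionised and the enoate geometry is untouched.

**Step 4**
Reactants: 7 racemic furyl carbinol diester
Product: 8 6-methoxy-6-oxohexyl (2E,5S)-5-(furan-2-yl)-5-hydroxy-3-methylpent-2-enoate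
Conditions: Ti(OiPr)4 (0.2 equiv), D-(−)-DIPT (0.24 equiv), TBHP (0.65 equiv), 4 Å MS, CH2Cl2, −20 °C; chromatography
Reagents that add atoms: none
Why: Sharpless-type kinetic resolution of a 2-furylcarbinol, in which the furan C2=C3 bond plays the part of the alkene of a secondary allylic alcohol, so with D-(−)-DIPT the (R)-carbinol should be oxidised quickly to a polar pyranone while the mismatched (S)-carbinol is left, and running past half conversion should raise its enantiopurity; this sets ring C2 of the target.

**Step 5**
Reactants: 8 (S)-furyl carbinol diester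
Product: 9 6-methoxy-6-oxohexyl (E)-4-[(2S)-6-hydroxy-3-oxo-3,6-dihydro-2H-pyran-2-yl]-3-methylbut-2-enoate (both C6 anomers)
Conditions: NBS (1.05 equiv), NaHCO3, THF–H2O (4:1), 0 °C
Reagents that add atoms: water, O
Why: Achmatowicz rearrangement, in which bromonium-induced hydration of the electron-rich furan gives a cis-enedione whose aldehyde is captured by the carbinol oxygen as a six-membered hemiacetal; the C–O bond at the stereocentre is never broken, so (S) is retained, and the electron-poor enoate does not compete for NBS.

**Step 6**
Reactants: 9 Achmatowicz lactol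
Product: 10 6-methoxy-6-oxohexyl (E)-3-methyl-4-[(2S)-3-oxo-3,6-dihydro-2H-pyran-2-yl]but-2-enoate
Conditions: Et3SiH (3 equiv), TFA, CH2Cl2, −40 °C
Reagents that add atoms: none
Why: Ionic (Kishi-type) lactol reduction, in which TFA ionises the hemiacetal to the conjugated oxocarbenium ion and Et3SiH delivers hydride to C6 at a temperature at which the enone, both esters and C2 should be untouched.

**Step 7**
Reactants: 10 (S)-2-substituted 2H-pyran-3(6H)-one
Product: 11 6-methoxy-6-oxohexyl (E)-4-[(2S)-4,5-epoxy-3-oxotetrahydropyran-2-yl]-3-methylbut-2-enoate (cis-oxirane, face not assigned)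
Conditions: 30 % H2O2, NaOH (0.1 equiv), MeOH–THF, 0 °C, short
Reagents that add atoms: hydrogen peroxide, OO
Why: Weitz–Scheffer nucleophilic epoxidation, in which hydroperoxide adds to C5 of the ring enone and the enolate closes on oxygen; the much less electrophilic β,β-disubstituted enoate is not attacked, and the two oxirane centres need no control because both become sp2 in step 8.

**Step 8**
Reactants: 11 epoxy ketone
Product: 12 6-methoxy-6-oxohexyl (E)-4-[(2S)-4-hydroxy-3-oxo-3,6-dihydro-2H-pyran-2-yl]-3-methylbut-2-enoate (C5-unsubstituted diosphenol)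
Conditions: Amberlyst-15, acetone–H2O (20:1), 0 °C to rt, short contact; filtered, concentrated cold, used at once
Reagents that add atoms: none
Why: Acid-catalysed isomerisation of an epoxy ketone to an α-hydroxy enone (known for steroidal 4,5-epoxy-3-ketones and for pyranone routes to maltol), in which water opens the protonated oxirane and the C5 hydroxyl is then lost from the C3/C4 enediol, which places the enol at C4=C5 directly; filtering off the resin ends the reaction without any base.

**Step 9**
Reactants: 13 ethyl (S)-3-hydroxybutanoate
Product: 14 ethyl (2S,3S)-3-hydroxy-2-methylbutanoate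
Conditions: LDA (2.2 equiv), THF, −78 to −20 °C; MeI, DMPU, −78 to 0 °C
Reagents that add atoms: iodomethane, CI
Why: Fráter–Seebach alkylation, in which the lithium-chelated alkoxide enolate is methylated on the face opposite the C3 methyl group, which should set C2 anti to the chiral-pool carbinol, i.e. (2S,3S).

**Step 10**
Reactants: 14 ethyl (2S,3S)-3-hydroxy-2-methylbutanoate
Product: 15 ethyl (2S,3S)-3-(tert-butyldimethylsilyloxy)-2-methylbutanoate
Conditions: TBSCl, imidazole, DMF, rt
Reagents that add atoms: tert-butyldimethylsilyl chloride, CC(C)(C)[Si](C)(C)Cl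
Why: Standard imidazole-promoted silylation of a secondary alcohol, giving an ether that should survive DIBAL, Grignard, Mitsunobu and thermal conditions and fall to fluoride at the end.

**Step 11**
Reactants: 15 silyloxy ester
Product: 16 (2S,3S)-3-(tert-butyldimethylsilyloxy)-2-methylbutanal
Conditions: DIBAL (1.05 equiv), CH2Cl2, −78 °C; MeOH at −78 °C, then aq. Rochelle salt; used without delay
Reagents that add atoms: none
Why: Partial ester reduction, in which the tetrahedral aluminium hemiacetal persists at −78 °C and collapses to the aldehyde only on quenching, and immediate use should avoid epimerisation at the α-carbon.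

**Step 12**
Reactants: 16 (2S,3S)-3-(tert-butyldimethylsilyloxy)-2-methylbutanal; 17 vinylmagnesium bromide
Product: 18 (4R,5S)-5-(tert-butyldimethylsilyloxy)-4-methylhex-1-en-3-ol (both C3 epimers)
Conditions: THF, −78 to 0 °C
Reagents that add atoms: none
Why: 1,2-Addition of a vinyl Grignard reagent to the aldehyde; the new carbinol centre forms as a Felkin/anti-Felkin mixture that is deliberately not separated because it is destroyed in step 14.

**Step 13**
Reactants: 12 C5-unsubstituted diosphenol; 18 secondary allylic alcohol (epimer mixture)
Product: 19 6-methoxy-6-oxohexyl (E)-4-[(2S)-4-{[(4R,5S)-5-(tert-butyldimethylsilyloxy)-4-methylhex-1-en-3-yl]oxy}-3-oxo-3,6-dihydro-2H-pyran-2-yl]-3-methylbut-2-enoate (both C3' epimers)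
Conditions: PPh3, DIAD (premixed, 0 °C), then 18, then 12, PhMe, 0 °C to rt; chromatography
Reagents that add atoms: none
Why: Mitsunobu etherification, in which the phenol-like enol OH of 12 protonates the PPh3–DIAD betaine and its oxygen displaces the oxyphosphonium group at the secondary allylic carbon under essentially neutral conditions; inversion at C3' is irrelevant, and ether arising from attack at the vinyl terminus is removed by chromatography.

**Step 14**
Reactants: 19 diosphenol secondary allyl enol ether (epimer mixture)
Product: 21 6-methoxy-6-oxohexyl (E)-4-[(2S)-5-[(2E,4R,5S)-5-(tert-butyldimethylsilyloxy)-4-methylhex-2-en-1-yl]-4-hydroxy-3-oxo-3,6-dihydro-2H-pyran-2-yl]-3-methylbut-2-enoate, via 3,4-diketone 20 (not isolated)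
Conditions: Eu(fod)3 (10 mol %), PhMe, 80 °C, Ar
Reagents that add atoms: none
Why: Concerted suprafacial [3,3]-sigmatropic (Claisen) shift of the allyl vinyl ether C5=C4–O–C3'–C2'=C1' through a chair, in which the O–C3' bond breaks while C5–C1' forms and the alkene moves to C2'=C3'. The closest known reaction type is the Claisen rearrangement of O-allyl ethers of cyclic 1,2-diketone enols to C-allyl diosphenols, which lanthanide fod complexes accelerate by chelating the ketone and ether oxygens. No ring is closed, since the pyranone is already in place. The only stereocentre created, C5 of diketone 20, is erased at once when 20 enolises toward C5 to the hydrogen-bonded tetrasubstituted enol, and C3' is destroyed, so both ether epimers should converge on 21. The step needs E geometry, secured by the branched C4' substituent lying pseudo-equatorial in the chair from either epimer, and it needs C2 and the enol position to stay intact, which the absence of Brønsted acid or base and the moderate temperature should secure.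

**Step 15**
Reactants: 21 protected target (TBS ether, methyl ester)
Product: 22 6-methoxy-6-oxohexyl (E)-4-[(2S)-4-hydroxy-5-[(2E,4R,5S)-5-hydroxy-4-methylhex-2-en-1-yl]-3-oxo-3,6-dihydro-2H-pyran-2-yl]-3-methylbut-2-enoate
Conditions: HF·pyridine, pyridine, THF, 0 °C to rt (plastic vessel); pH 7 buffer work-up
Reagents that add atoms: none
Why: Fluoride-driven cleavage of the secondary TBS ether under weakly acidic, buffered conditions, which avoids basic fluoride sources that could move the enol or epimerise C2.

**Step 16**
Reactants: 22 methyl ester of the target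
Product: 23 6,7-diketothiomarinolic acid C6
Conditions: pig-liver esterase, 0.1 M phosphate buffer pH 7, acetone (10 % v/v), 25 °C, monitored; then pH 4, EtOAc
Reagents that add atoms: water, O
Why: Enzymatic ester hydrolysis at neutral pH, in which the unhindered saturated methyl ester is a normal substrate of the serine hydrolase whereas the conjugated β,β-disubstituted enoate is a poor acyl donor, so the acid should be freed without hydroxide and without touching C2 or the diosphenol.

**Compound list**
1 | 3-methylbut-2-enoic acid | CC(C)=CC(=O)O | starting material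
2 | 1,1-bis(trimethylsilyloxy)-3-methylbuta-1,3-diene | C=C(C)C=C(O[Si](C)(C)C)O[Si](C)(C)C | intermediate
3 | furfural | O=Cc1ccco1 | starting material
4 | trimethylsilyl (E)-5-(furan-2-yl)-3-methyl-5-(trimethylsilyloxy)pent-2-enoate (racemic, not isolated) | C/C(=C\C(=O)O[Si](C)(C)C)CC(O[Si](C)(C)C)c1ccco1 | intermediate
5 | racemic (E)-5-(furan-2-yl)-5-hydroxy-3-methylpent-2-enoic acid | C/C(=C\C(=O)O)CC(O)c1ccco1 | intermediate
6 | methyl 6-bromohexanoate | COC(=O)CCCCCBr | starting material
7 | racemic 6-methoxy-6-oxohexyl (E)-5-(furan-2-yl)-5-hydroxy-3-methylpent-2-enoate | C/C(=C\C(=O)OCCCCCC(=O)OC)CC(O)c1ccco1 | intermediate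
8 | 6-methoxy-6-oxohexyl (2E,5S)-5-(furan-2-yl)-5-hydroxy-3-methylpent-2-enoate | C/C(=C\C(=O)OCCCCCC(=O)OC)C[C@H](O)c1ccco1 | intermediate
9 | Achmatowicz lactol, (2S), C6 anomers | C/C(=C\C(=O)OCCCCCC(=O)OC)C[C@@H]1OC(O)C=CC1=O | intermediate
10 | (2S)-2-substituted 2H-pyran-3(6H)-one | C/C(=C\C(=O)OCCCCCC(=O)OC)C[C@@H]1OCC=CC1=O | intermediate
11 | (2S)-4,5-epoxy-3-oxotetrahydropyran (oxirane face not assigned) | C/C(=C\C(=O)OCCCCCC(=O)OC)C[C@@H]1OCC2OC2C1=O | intermediate
12 | (2S)-4-hydroxy-2H-pyran-3(6H)-one, C5-unsubstituted diosphenol | C/C(=C\C(=O)OCCCCCC(=O)OC)C[C@@H]1OCC=C(O)C1=O | intermediate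
13 | ethyl (S)-3-hydroxybutanoate | CCOC(=O)C[C@H](C)O | starting material
14 | ethyl (2S,3S)-3-hydroxy-2-methylbutanoate | CCOC(=O)[C@@H](C)[C@H](C)O | intermediate
15 | ethyl (2S,3S)-3-(tert-butyldimethylsilyloxy)-2-methylbutanoate | CCOC(=O)[C@@H](C)[C@H](C)O[Si](C)(C)C(C)(C)C | intermediate
16 | (2S,3S)-3-(tert-butyldimethylsilyloxy)-2-methylbutanal | O=C[C@@H](C)[C@H](C)O[Si](C)(C)C(C)(C)C | intermediate
17 | vinylmagnesium bromide | C=C[Mg]Br | starting material
18 | (4R,5S)-5-(tert-butyldimethylsilyloxy)-4-methylhex-1-en-3-ol, both C3 epimers | C=CC(O)[C@@H](C)[C@H](C)O[Si](C)(C)C(C)(C)C | intermediate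
19 | diosphenol secondary allyl enol ether, (2S,4'R,5'S), both C3' epimers | C/C(=C\C(=O)OCCCCCC(=O)OC)C[C@@H]1OCC=C(OC(C=C)[C@@H](C)[C@H](C)O[Si](C)(C)C(C)(C)C)C1=O | intermediate
20 | C5-allylated 3,4-diketone, C5 epimers (not isolated) | C/C(=C\C(=O)OCCCCCC(=O)OC)C[C@@H]1OCC(C/C=C/[C@@H](C)[C@H](C)O[Si](C)(C)C(C)(C)C)C(=O)C1=O | intermediate
21 | protected target (TBS ether, methyl ester) | C/C(=C\C(=O)OCCCCCC(=O)OC)C[C@@H]1OCC(C/C=C/[C@@H](C)[C@H](C)O[Si](C)(C)C(C)(C)C)=C(O)C1=O | intermediate
22 | methyl ester of the target | C/C(=C\C(=O)OCCCCCC(=O)OC)C[C@@H]1OCC(C/C=C/[C@@H](C)[C@H](C)O)=C(O)C1=O | intermediate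
23 | 6,7-diketothiomarinolic acid C6 | C/C(=C\C(=O)OCCCCCC(=O)O)C[C@@H]1OCC(C/C=C/[C@@H](C)[C@H](C)O)=C(O)C1=O | target

**Total step count:** 16
**Longest linear sequence:** 12 (steps 1–8, then 13–16)

**Steps most likely to fail**

Step 8 (oxirane to diosphenol).
- What may go wrong: opening at the secondary, inductively deactivated C5 may be slow. Acyl migration with ring contraction may compete. Acid-catalysed enolisation toward C2 may cause racemisation and drift of the enol.
- Fallback: it sets out from enone 10 and comes back at diosphenol 12. RhCl(PPh3)3-catalysed 1,4-hydrosilylation of the ring enone with Et3SiH would give the triethylsilyl enol ether F1, with its double bond fixed at C3=C4. Rubottom oxidation (mCPBA, NaHCO3, CH2Cl2, then dilute acetic acid) would give the 4-hydroxy ketone F2. Dess–Martin oxidation of this acyloin would give the C5-unsubstituted 3,4-diketone F3, which should enolise toward the unhindered C5 methylene to 12. The oxygen is thus brought in by electrophilic oxidation of a regiodefined enol ether instead of by opening an oxirane.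

Step 13 (Mitsunobu etherification).
- What may go wrong: activation of the α-branched carbinol may be sluggish. Attack at the vinyl terminus, elimination toward a diene, and alkylation at carbon instead of oxygen are all possible.
- Fallback: it sets out from alcohol 18 and diosphenol 12 and comes back at ether 19. Alcohol 18 would be acylated (ClCO2Me, pyridine) to the secondary allylic methyl carbonate F4. This would be coupled with the sodium salt of 12 by rhodium-catalysed allylic etherification (RhCl(PPh3)3 modified with P(OMe)3, THF). That substitution runs through an enyl (σ+π) rhodium species and keeps the new C–O bond at the carbon that bore the leaving group.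

Step 14 (Claisen shift and enolisation).
- What may go wrong: the rearrangement may proceed only at temperatures at which the transient diketone or the product enolises toward C2. That would cost the C2 configuration and move the enol. The E selectivity may also erode.
- Fallback: it sets out from ether 19, comes back at 21 and makes no new compound (F0). Catalytic Pd(PPh3)4 in THF at rt would ionise the allylic O–C3' bond to a π-allylpalladium/diosphenolate ion pair. Return at oxygen is reversible, whereas attack of the soft C5 carbon on the unsubstituted allyl terminus C1' is not. The same linear E product should therefore accumulate through diketone 20 by an ionic, metal-catalysed O-to-C transfer, at a temperature at which tautomer drift is slow.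

**Further compounds**
F1 | step 8 | 6-methoxy-6-oxohexyl (E)-3-methyl-4-[(2S)-3-(triethylsilyloxy)-5,6-dihydro-2H-pyran-2-yl]but-2-enoate | C/C(=C\C(=O)OCCCCCC(=O)OC)C[C@@H]1OCCC=C1O[Si](CC)(CC)CC
F2 | step 8 | 6-methoxy-6-oxohexyl (E)-4-[(2S)-4-hydroxy-3-oxotetrahydropyran-2-yl]-3-methylbut-2-enoate (C4 epimers) | C/C(=C\C(=O)OCCCCCC(=O)OC)C[C@@H]1OCCC(O)C1=O
F3 | step 8 | 6-methoxy-6-oxohexyl (E)-4-[(2S)-3,4-dioxotetrahydropyran-2-yl]-3-methylbut-2-enoate | C/C(=C\C(=O)OCCCCCC(=O)OC)C[C@@H]1OCCC(=O)C1=O
F4 | step 13 | (4R,5S)-5-(tert-butyldimethylsilyloxy)-4-methylhex-1-en-3-yl methyl carbonate (both C3 epimers) | C=CC(OC(=O)OC)[C@@H](C)[C@H](C)O[Si](C)(C)C(C)(C)C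
F0 | step 14 | none | none
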